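A direct plan would build ring C onto a finished ring A: phloroglucinol A1 would be condensed thermally with methyl 2-methoxy-3-(4-methoxyphenyl)-3-oxopropanoate A2 to give ermanin A3.
Ermanin A3 would be dibrominated at C6 and C8 to the 6,8-dibromide A4, and both bromides would then be exchanged for methoxide under copper catalysis to give the target.
Its weakest points would be:
- The pyrone annulation of the α-methoxy ketoester A2 with A1 near 230 °C would have no close precedent, and O-acylation, coumarin formation and thermal decomposition would compete.
- The double copper-mediated methoxylation of A4 would need a large excess of methoxide at about 110 °C on a substrate with two free phenols, so hydrodebromination, mono-exchange and pyrone opening would threaten the last step.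
- The 6- and 8-methoxy groups would be put on by a halogenation/substitution detour that builds no skeleton, because ring A would be bought without them.

**Retrosynthetic overview**
- Ring A (C4a, C5–C8, C8a) is read as a folded poly-β-carbonyl chain: C5 and C7 are carbonyl carbons and end as OH, while C6 and C8 are methoxymethine carbons and end as OMe.
- Disconnections: C4a–C5 and C5–C6 are made last (Claisen closure, C5 from dimethyl carbonate), C7–C8 by lateral acylation, and C2–C1' by Suzuki coupling.
- Ring order: ring C is never closed, because kojic acid supplies O1, C2, C3 with its oxygen, C4=O, C4a, C8a and C8 with its oxygen. Ring B is attached second and ring A closes last on the pyranone.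
- The design needs no annulation onto phloroglucinol, no halogen handle on ring A and no late C–O coupling: every oxygen of ring A is in place before the ring exists, and OH versus OMe is decided by oxidation level.

Key step: step 5

Remark: atoms of the target are numbered as in a flavone (O1, C2–C4, C4a, C5–C8, C8a); the pyranone intermediates are named with their own ring numbering.

Step 1
Reactants: 1 kojic acid (5-hydroxy-2-(hydroxymethyl)-4H-pyran-4-one)
Product: 2 6-bromokojic acid (2-bromo-3-hydroxy-6-(hydroxymethyl)-4H-pyran-4-one)
Conditions: NBS (1.05 equiv), DMF, 0 °C → rt, dark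
Reagents that add atoms: N-bromosuccinimide, O=C1CCC(=O)N1Br
Why: Electrophilic bromination of an enol: the free 5-OH makes C6 the β-carbon of an enol (HO–C5=C6), far more nucleophilic than C3, so bromine should enter only at the carbon that becomes C2 of the flavone.

Step 2
Reactants: 2 6-bromokojic acid
Product: 3 2-bromo-3-methoxy-6-(methoxymethyl)-4H-pyran-4-one
Conditions: MeI (8 equiv), Ag2O (3 equiv), CaSO4, MeCN, 40 °C, dark
Reagents that add atoms: iodomethane, CI
Why: Purdie methylation (Ag2O-mediated Williamson etherification) should etherify the acidic enol OH and the primary alcohol in one operation without free alkoxide, which could displace the vinylogous acyl bromide, and it removes the maltol-type O,O-chelating site before the palladium step.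

Step 3
Reactants: 3 2-bromo-3-methoxy-6-(methoxymethyl)-4H-pyran-4-one; 4 4-methoxyphenylboronic acid
Product: 5 3-methoxy-6-(methoxymethyl)-2-(4-methoxyphenyl)-4H-pyran-4-one
Conditions: Pd(PPh3)4 (5 mol %), K2CO3 (2.5 equiv), 1,4-dioxane/H2O 4:1, 85 °C, N2
Reagents that add atoms: none
Why: Suzuki–Miyaura coupling: the C–Br bond at the β-carbon of the enone (a vinylogous acyl bromide) should add readily to zerovalent palladium, and ring B is transferred from boron under carbonate conditions that leave the pyranone intact.

Step 4
Reactants: 5 3-methoxy-6-(methoxymethyl)-2-(4-methoxyphenyl)-4H-pyran-4-one; 6 N,2-dimethoxy-N-methylacetamide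
Product: 9 1,3-dimethoxy-1-[5-methoxy-6-(4-methoxyphenyl)-4-oxo-4H-pyran-2-yl]propan-2-one (racemic), via lateral lithium dienolate 7 (not isolated), via lithium hemiaminal adduct 8 (not isolated)
Conditions: LiN(SiMe3)2 (1.1 equiv), THF, −78 °C, 30 min; 6 (1.3 equiv), −78 → −20 °C; 1 M HCl, 0 °C
Reagents that add atoms: none
Why: Lateral (vinylogous) deprotonation of the 6-CH2OMe group gives a cross-conjugated dienolate that is acylated at the exocyclic carbon, the site that keeps the pyranone intact, in a Weinreb ketone synthesis whose chelated adduct 8 keeps the acidic product away from the anion so that one equivalent of base suffices; the new stereocentre at C8 is racemic and becomes sp2 in step 5.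

Step 5
Reactants: 9 1,3-dimethoxy-1-[5-methoxy-6-(4-methoxyphenyl)-4-oxo-4H-pyran-2-yl]propan-2-one; 10 dimethyl carbonate
Product: 13 5,7-dihydroxy-3,6,8-trimethoxy-2-(4-methoxyphenyl)-4H-chromen-4-one, via dilithium dianion 11 (not isolated), via keto ester 12 (not isolated)
Conditions: LiN(iPr)2 (3.1 equiv), THF, −78 → −40 °C; 10 (1.5 equiv), −78 → 0 °C; then MeOH, Mg(OMe)2 (4 equiv), reflux, N2; 2 M HCl, 50 °C
Reagents that add atoms: none
Why: Three equivalents of amide base form dianion 11 (the C8 carbanion delocalised through the pyranone to O4, plus the C6 ketone enolate) and keep the product deprotonated, and dimethyl carbonate acylates the last-formed, most basic carbon C6, as in the terminal acylation of β-dicarbonyl dianions, to give keto ester 12. In methanol, Mg(OMe)2 allows proton exchange among the anions of 12, and the form deprotonated at C8 carries charge on pyranone C5 (flavone C4a), which attacks the ester carbonyl C5 in a 6-(enolexo)-exo-trig Claisen (Dieckmann-type) C-acylation templated by magnesium chelation; loss of methoxide and two enolisations then aromatise ring A. The closest known reaction type is the biogenetic-type Claisen cyclisation of 3,5,7-triketo esters, free or masked as 4-pyranones, to acylphloroglucinols with Mg(OMe)2. Ring A is thus closed at the carbon–carbon bond C4a–C5 onto the intact ring C, and no stereocentre has to be controlled because C6 and C8 of 12 become sp2. The step needs C-acylation at C4a in preference to other closures: O-attack would give four- or eight-membered rings, and the alternative aldol closures create quaternary carbons that cannot aromatise and should revert, so the aromatic flavone is the only irreversible outlet. The substitution pattern is set by the chain itself, with OH only at the former carbonyl carbons C5 and C7 and OMe on C6 and C8, and the final warm acid treatment should reclose any pyranone that methoxide may have opened.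

**Compound list**
1 | kojic acid (5-hydroxy-2-(hydroxymethyl)-4H-pyran-4-one) | OCc1cc(=O)c(O)co1 | starting material
2 | 6-bromokojic acid (2-bromo-3-hydroxy-6-(hydroxymethyl)-4H-pyran-4-one) | OCc1cc(=O)c(O)c(Br)o1 | intermediate
3 | 2-bromo-3-methoxy-6-(methoxymethyl)-4H-pyran-4-one | COCc1cc(=O)c(OC)c(Br)o1 | intermediate
4 | 4-methoxyphenylboronic acid | OB(O)c1ccc(OC)cc1 | starting material
5 | 3-methoxy-6-(methoxymethyl)-2-(4-methoxyphenyl)-4H-pyran-4-one | COCc1cc(=O)c(OC)c(-c2ccc(OC)cc2)o1 | intermediate
6 | N,2-dimethoxy-N-methylacetamide | COCC(=O)N(C)OC | starting material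
7 | lithium 3-methoxy-6-(methoxymethylidene)-2-(4-methoxyphenyl)-6H-pyran-4-olate (lateral dienolate of 5, exocyclic double-bond geometry not defined) | [Li+].[O-]C1=CC(=COC)OC(-c2ccc(OC)cc2)=C1OC | intermediate
8 | lithium 1,3-dimethoxy-2-[methoxy(methyl)amino]-1-[5-methoxy-6-(4-methoxyphenyl)-4-oxo-4H-pyran-2-yl]propan-2-olate (mixture of diastereomers, racemic) | [Li+].[O-]C(COC)(N(C)OC)C(OC)c1cc(=O)c(OC)c(-c2ccc(OC)cc2)o1 | intermediate
9 | 1,3-dimethoxy-1-[5-methoxy-6-(4-methoxyphenyl)-4-oxo-4H-pyran-2-yl]propan-2-one (racemic, enolisable) | COCC(=O)C(OC)c1cc(=O)c(OC)c(-c2ccc(OC)cc2)o1 | intermediate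
10 | dimethyl carbonate | COC(=O)OC | starting material
11 | dilithium dianion of 9 (C8 dienolate through the pyranone to O4 plus C6 ketone enolate, double-bond geometries not defined) | [Li+].[Li+].[O-]C(=COC)C(OC)=C1C=C([O-])C(OC)=C(-c2ccc(OC)cc2)O1 | intermediate
12 | methyl 2,4-dimethoxy-4-[5-methoxy-6-(4-methoxyphenyl)-4-oxo-4H-pyran-2-yl]-3-oxobutanoate (mixture of diastereomers, racemic, enolisable) | COC(=O)C(OC)C(=O)C(OC)c1cc(=O)c(OC)c(-c2ccc(OC)cc2)o1 | intermediate
13 | 5,7-dihydroxy-3,6,8-trimethoxy-2-(4-methoxyphenyl)-4H-chromen-4-one (achiral) | COc1ccc(-c2oc3c(OC)c(O)c(OC)c(O)c3c(=O)c2OC)cc1 | target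

Total step count: 5. Longest linear sequence: 5 steps (from kojic acid 1).

**Steps most likely to fail**

1. Step 5. What may go wrong: proton transfer from freshly formed 12 to unreacted dianion could stall the carbomethoxylation, or methoxide could cleave the tricarbonyl chain (retro-Claisen) before it closes. The fallback sets out from 5 and comes back at 13, passing through an isolated 12. The dienolate 7, generated from 5 with LiN(SiMe3)2 as in step 4, would be trapped with CO2 and acidified to give 2-methoxy-2-[5-methoxy-6-(4-methoxyphenyl)-4-oxo-4H-pyran-2-yl]acetic acid F1, to be used at once because it is a vinylogous β-keto acid. CDI would convert this acid into the acyl imidazolide F2. The imidazolide would be C-acylated in a magnesium-mediated decarboxylative Claisen condensation (MgCl2, Et3N, MeCN) by potassium methyl methoxymalonate F3, itself made from dimethyl methoxymalonate and one equivalent of KOH in MeOH; this gives 12 without any dianion. Isolated 12 would then be closed without base by heating in Ph2O at about 220 °C: loss of MeOH gives the acylketene F4, whose dienol form should undergo 6π-electrocyclisation onto C4a, as in the closing stage of a Danheiser benzannulation, and tautomerise to 13.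

2. Step 4. What may go wrong: the stabilised dienolate may add too slowly to the amide, so that proton exchange and self-condensation of the pyranone take over. The fallback sets out from 5 and comes back at 9. The same dienolate 7 would be added to methoxyacetaldehyde, a far stronger electrophile, in an aldol addition that gives 1,3-dimethoxy-1-[5-methoxy-6-(4-methoxyphenyl)-4-oxo-4H-pyran-2-yl]propan-2-ol F5 as a diastereomer mixture. Dess–Martin periodinane in CH2Cl2 would then oxidise the secondary alcohol to 9.

3. Step 2. What may go wrong: etherification of the primary hydroxyl under Ag2O may stay incomplete, or bromide may be lost by substitution at the vinylogous acyl bromide. The fallback sets out from 1 and comes back at 3, replacing steps 1 and 2, and makes the primary ether by substitution at carbon before bromine is present. SOCl2 would convert 1 into chlorokojic acid (2-(chloromethyl)-5-hydroxy-4H-pyran-4-one) F6. NaOMe in MeOH would displace the chloride to give 5-hydroxy-2-(methoxymethyl)-4H-pyran-4-one F7. NBS would brominate the enol β-carbon to give 2-bromo-3-hydroxy-6-(methoxymethyl)-4H-pyran-4-one F8, and MeI with K2CO3 in acetone would methylate the acidic enol OH to give 3.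

**Further compounds**
F1 | step 5 | 2-methoxy-2-[5-methoxy-6-(4-methoxyphenyl)-4-oxo-4H-pyran-2-yl]acetic acid (racemic) | COC(C(=O)O)c1cc(=O)c(OC)c(-c2ccc(OC)cc2)o1
F2 | step 5 | 1-(1H-imidazol-1-yl)-2-methoxy-2-[5-methoxy-6-(4-methoxyphenyl)-4-oxo-4H-pyran-2-yl]ethan-1-one (racemic) | COC(C(=O)n1ccnc1)c1cc(=O)c(OC)c(-c2ccc(OC)cc2)o1
F3 | step 5 | potassium 2,3-dimethoxy-3-oxopropanoate (potassium methyl methoxymalonate, racemic) | COC(C(=O)[O-])C(=O)OC.[K+]
F4 | step 5 | 2,4-dimethoxy-4-[5-methoxy-6-(4-methoxyphenyl)-4-oxo-4H-pyran-2-yl]but-1-ene-1,3-dione (acylketene, racemic) | COC(=C=O)C(=O)C(OC)c1cc(=O)c(OC)c(-c2ccc(OC)cc2)o1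
F5 | step 4 | 1,3-dimethoxy-1-[5-methoxy-6-(4-methoxyphenyl)-4-oxo-4H-pyran-2-yl]propan-2-ol (mixture of diastereomers, racemic) | COCC(O)C(OC)c1cc(=O)c(OC)c(-c2ccc(OC)cc2)o1
F6 | step 2 | chlorokojic acid (2-(chloromethyl)-5-hydroxy-4H-pyran-4-one) | ClCc1cc(=O)c(O)co1
F7 | step 2 | 5-hydroxy-2-(methoxymethyl)-4H-pyran-4-one | COCc1cc(=O)c(O)co1
F8 | step 2 | 2-bromo-3-hydroxy-6-(methoxymethyl)-4H-pyran-4-one | COCc1cc(=O)c(O)c(Br)o1
A1 | direct plan | phloroglucinol (benzene-1,3,5-triol) | Oc1cc(O)cc(O)c1
A2 | direct plan | methyl 2-methoxy-3-(4-methoxyphenyl)-3-oxopropanoate (racemic) | COC(=O)C(OC)C(=O)c1ccc(OC)cc1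
A3 | direct plan | ermanin (5,7-dihydroxy-3-methoxy-2-(4-methoxyphenyl)-4H-chromen-4-one) | COc1ccc(cc1)-c1oc2cc(O)cc(O)c2c(=O)c1OC
A4 | direct plan | 6,8-dibromo-5,7-dihydroxy-3-methoxy-2-(4-methoxyphenyl)-4H-chromen-4-one | COc1ccc(cc1)-c1oc2c(Br)c(O)c(Br)c(O)c2c(=O)c1OC
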